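## Retrosynthetic overview

1. The target (16) ⇒ its tri-O-benzyl ether 15 (global debenzylation last); the 6E alkene ⇒ sp3–sp2 Negishi coupling of a primary alkylzinc with (E)-2-bromobut-2-ene.
2. Key disconnection: the pyridine C3–acyl bond and both methyl stereocentres are traced to one step, an enantioselective rhodium-catalysed desymmetrising cross-coupling of a 3-pyridylzinc with meso-2,4-dimethylglutaric anhydride. This replaces the usual addition of a metalated pyridine to a separately built chiral aldehyde.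
3. The pyridylzinc comes from 3-bromo-2,4-dichloropyridine by double SNAr, C5 iodination and an iodide-selective Suzuki coupling.
4. No ring is constructed: pyridine ring A and phenol ring B are bought and joined first (Suzuki); the 2-pyridone tautomer of ring A is revealed in the last step.

Assumption: the (S) enantiomer of t-Bu-PHOX is taken to direct rhodium into the acyl C–O bond next to the carbon that becomes the (S)-configured α-keto centre; if the sense proves opposite, the (R) ligand is used with no other change. Compounds 1, 2 (1 M in benzyl alcohol), 5, 7 and 13 are taken to be catalogue items.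

## Route

Step 1
Reactants: 1 3-bromo-2,4-dichloropyridine; 2 sodium benzyloxide
Product: 3 2,4-bis(benzyloxy)-3-bromopyridine
Conditions: NaOBn (2.3 equiv, 1 M in BnOH), DMF, 0 → 70 °C
Reagents that add atoms: sodium benzyloxide (2), [Na+].[O-]Cc1ccccc1
Why: Double nucleophilic aromatic substitution (SNAr) at the 4- and 2-chlorides, both activated by the ring nitrogen, while the 3-bromide is not activated and stays.

Step 2
Reactants: 3 2,4-bis(benzyloxy)-3-bromopyridine
Product: 4 2,4-bis(benzyloxy)-3-bromo-5-iodopyridine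
Conditions: NIS (1.1 equiv), TFA (0.2 equiv), MeCN, 40 °C
Reagents that add atoms: N-iodosuccinimide, O=C1CCC(=O)N1I
Why: Electrophilic aromatic iodination at C5, the only free position that is ortho/para to both alkoxy donors; the benzyl rings are not activated.

Step 3
Reactants: 4 2,4-bis(benzyloxy)-3-bromo-5-iodopyridine; 5 4-(benzyloxy)phenylboronic acid
Product: 6 2,4-bis(benzyloxy)-5-[4-(benzyloxy)phenyl]-3-bromopyridine
Conditions: Pd(PPh3)4 (5 mol %), Na2CO3 (2 M aq), DME, 70 °C
Reagents that add atoms: 4-(benzyloxy)phenylboronic acid (5), OB(O)c1ccc(OCc2ccccc2)cc1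
Why: Suzuki–Miyaura coupling; zerovalent palladium inserts into the C–I bond far faster than into the electron-rich C–Br bond flanked by two benzyloxy groups, so the bromide survives as the later metalation handle.

Step 4
Reactants: 6 2,4-bis(benzyloxy)-5-[4-(benzyloxy)phenyl]-3-bromopyridine; 7 meso-2,4-dimethylglutaric anhydride (cis-(3R,5S)-3,5-dimethyloxane-2,6-dione)
Product: 10 (2R,4S)-5-{2,4-bis(benzyloxy)-5-[4-(benzyloxy)phenyl]pyridin-3-yl}-2,4-dimethyl-5-oxopentanoic acid, via pyridin-3-yllithium 8 (not isolated), via pyridin-3-ylzinc chloride 9 (not isolated)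
Conditions: n-BuLi (1.05 equiv), THF, −78 °C; ZnCl2 (1.1 equiv), −78 °C → rt; then 7 (1.5 equiv), [Rh(nbd)Cl]2 (5 mol %), (S)-t-Bu-PHOX (10 mol %), THF/DMF, 50 °C; 1 M HCl work-up
Reagents that add atoms: meso-2,4-dimethylglutaric anhydride (7), C[C@H]1C[C@@H](C)C(=O)OC1=O; n-BuLi, [Li]CCCC (Li in 8 only); ZnCl2, Cl[Zn]Cl (Zn and Cl in 9 only)
Why: Proposed new method: after Br/Li exchange and transmetalation to zinc, monovalent rhodium bound to the chiral phosphinooxazoline inserts into one of the two enantiotopic acyl C–O bonds of the meso anhydride, the acyl rhodium carboxylate transmetalates with arylzinc 9 and reductive elimination gives the ketone, so the syn relation of the two methyl groups comes from the meso substrate and their absolute configuration from the catalyst in the same step that makes the pyridine–acyl bond; the closest known reactions are the rhodium/t-Bu-PHOX-catalysed enantioselective cross-coupling of alkylzinc halides with this same anhydride and arylzinc openings of meso succinic anhydrides, and the extension to a di-ortho-alkoxy heteroarylzinc is untested.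

Step 5
Reactants: 10 (2R,4S)-5-{2,4-bis(benzyloxy)-5-[4-(benzyloxy)phenyl]pyridin-3-yl}-2,4-dimethyl-5-oxopentanoic acid
Product: 11 (2S,4R)-1-{2,4-bis(benzyloxy)-5-[4-(benzyloxy)phenyl]pyridin-3-yl}-5-hydroxy-2,4-dimethylpentan-1-one
Conditions: BH3·THF (2.2 equiv), THF, −10 → 0 °C; MeOH quench
Reagents that add atoms: none
Why: Chemoselective borane reduction; the carboxylic acid is reduced through its acyloxyborane much faster than the hindered, twisted di-ortho-alkoxy pyridyl ketone, and no stereocentre is touched.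

Step 6
Reactants: 11 (2S,4R)-1-{2,4-bis(benzyloxy)-5-[4-(benzyloxy)phenyl]pyridin-3-yl}-5-hydroxy-2,4-dimethylpentan-1-one
Product: 12 (2S,4R)-1-{2,4-bis(benzyloxy)-5-[4-(benzyloxy)phenyl]pyridin-3-yl}-5-iodo-2,4-dimethylpentan-1-one
Conditions: I2, PPh3, imidazole, CH2Cl2, 0 °C → rt
Reagents that add atoms: iodine, II
Why: Appel-type (Garegg–Samuelsson) iodination of the primary alcohol under nearly neutral conditions, which drains the open hydroxy ketone from any lactol equilibrium and does not enolise the α-keto stereocentre.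

Step 7
Reactants: 12 (2S,4R)-1-{2,4-bis(benzyloxy)-5-[4-(benzyloxy)phenyl]pyridin-3-yl}-5-iodo-2,4-dimethylpentan-1-one; 13 (E)-2-bromobut-2-ene
Product: 15 (2S,4R,6E)-1-{2,4-bis(benzyloxy)-5-[4-(benzyloxy)phenyl]pyridin-3-yl}-2,4,6-trimethyloct-6-en-1-one, via alkylzinc iodide 14 (not isolated)
Conditions: Zn dust (activated with BrCH2CH2Br/TMSCl), LiCl, THF, 35 °C; then 13 (1.5 equiv), Pd(OAc)2 (3 mol %), SPhos (6 mol %), THF, 45 °C
Reagents that add atoms: (E)-2-bromobut-2-ene (13), C/C=C(\C)Br; zinc, [Zn] (Zn in 14 only)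
Why: LiCl-assisted zinc insertion into the primary C–I bond tolerates the hindered ketone, and the Negishi coupling at zerovalent palladium retains the alkenyl bromide geometry, giving the 6E alkene without involving either stereocentre.

Step 8
Reactants: 15 (2S,4R,6E)-1-{2,4-bis(benzyloxy)-5-[4-(benzyloxy)phenyl]pyridin-3-yl}-2,4,6-trimethyloct-6-en-1-one
Product: 16 4-hydroxy-5-(4-hydroxyphenyl)-3-[(2S,4R,6E)-2,4,6-trimethyloct-6-enoyl]pyridin-2(1H)-one
Conditions: BCl3 (6 equiv), pentamethylbenzene (9 equiv), CH2Cl2, −78 °C; MeOH quench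
Reagents that add atoms: none
Why: Lewis-acid debenzylation of the phenyl and both pyridyl benzyl ethers at −78 °C, with pentamethylbenzene trapping the benzyl cation so the trisubstituted alkene is neither benzylated nor protonated; the freed 2-hydroxypyridine tautomerises to the 2-pyridone and the stereocentres are untouched.

## Compound list

1 | 3-bromo-2,4-dichloropyridine | Clc1ccnc(Cl)c1Br | starting material
2 | sodium benzyloxide | [Na+].[O-]Cc1ccccc1 | starting material
3 | 2,4-bis(benzyloxy)-3-bromopyridine | Brc1c(OCc2ccccc2)nccc1OCc1ccccc1 | intermediate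
4 | 2,4-bis(benzyloxy)-3-bromo-5-iodopyridine | Brc1c(OCc2ccccc2)ncc(I)c1OCc1ccccc1 | intermediate
5 | 4-(benzyloxy)phenylboronic acid | OB(O)c1ccc(OCc2ccccc2)cc1 | starting material
6 | 2,4-bis(benzyloxy)-5-[4-(benzyloxy)phenyl]-3-bromopyridine | Brc1c(OCc2ccccc2)ncc(-c2ccc(OCc3ccccc3)cc2)c1OCc1ccccc1 | intermediate
7 | meso-2,4-dimethylglutaric anhydride, cis-(3R,5S)-3,5-dimethyloxane-2,6-dione | C[C@H]1C[C@@H](C)C(=O)OC1=O | starting material
8 | {2,4-bis(benzyloxy)-5-[4-(benzyloxy)phenyl]pyridin-3-yl}lithium (not isolated) | [Li]c1c(OCc2ccccc2)ncc(-c2ccc(OCc3ccccc3)cc2)c1OCc1ccccc1 | intermediate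
9 | {2,4-bis(benzyloxy)-5-[4-(benzyloxy)phenyl]pyridin-3-yl}zinc chloride (not isolated) | Cl[Zn]c1c(OCc2ccccc2)ncc(-c2ccc(OCc3ccccc3)cc2)c1OCc1ccccc1 | intermediate
10 | (2R,4S)-5-{2,4-bis(benzyloxy)-5-[4-(benzyloxy)phenyl]pyridin-3-yl}-2,4-dimethyl-5-oxopentanoic acid | OC(=O)[C@H](C)C[C@H](C)C(=O)c1c(OCc2ccccc2)ncc(-c2ccc(OCc3ccccc3)cc2)c1OCc1ccccc1 | intermediate
11 | (2S,4R)-1-{2,4-bis(benzyloxy)-5-[4-(benzyloxy)phenyl]pyridin-3-yl}-5-hydroxy-2,4-dimethylpentan-1-one | OC[C@H](C)C[C@H](C)C(=O)c1c(OCc2ccccc2)ncc(-c2ccc(OCc3ccccc3)cc2)c1OCc1ccccc1 | intermediate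
12 | (2S,4R)-1-{2,4-bis(benzyloxy)-5-[4-(benzyloxy)phenyl]pyridin-3-yl}-5-iodo-2,4-dimethylpentan-1-one | IC[C@H](C)C[C@H](C)C(=O)c1c(OCc2ccccc2)ncc(-c2ccc(OCc3ccccc3)cc2)c1OCc1ccccc1 | intermediate
13 | (E)-2-bromobut-2-ene (methyl groups cis) | C/C=C(\C)Br | starting material
14 | [(2R,4S)-5-{2,4-bis(benzyloxy)-5-[4-(benzyloxy)phenyl]pyridin-3-yl}-2,4-dimethyl-5-oxopentyl]zinc iodide (not isolated) | I[Zn]C[C@H](C)C[C@H](C)C(=O)c1c(OCc2ccccc2)ncc(-c2ccc(OCc3ccccc3)cc2)c1OCc1ccccc1 | intermediate
15 | (2S,4R,6E)-1-{2,4-bis(benzyloxy)-5-[4-(benzyloxy)phenyl]pyridin-3-yl}-2,4,6-trimethyloct-6-en-1-one | C/C=C(\C)C[C@H](C)C[C@H](C)C(=O)c1c(OCc2ccccc2)ncc(-c2ccc(OCc3ccccc3)cc2)c1OCc1ccccc1 | intermediate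
16 | 4-hydroxy-5-(4-hydroxyphenyl)-3-[(2S,4R,6E)-2,4,6-trimethyloct-6-enoyl]pyridin-2(1H)-one | C/C=C(\C)C[C@H](C)C[C@H](C)C(=O)c1c(O)c(-c2ccc(O)cc2)c[nH]c1=O | target

## Step count and risks

Total steps: 8. Longest linear sequence: 8 steps (1 → 16).

The three steps most likely to fail:

**Step 4 (desymmetrising cross-coupling).** The di-ortho-alkoxy pyridylzinc may transmetalate too slowly or give low enantioselectivity, and the pyridine nitrogen may bind rhodium. The fallback sets out from anhydride 7 and bromide 6 and comes back to the route at hydroxy ketone 11, so it replaces steps 4 and 5. Cinchona-alkaloid-mediated methanolysis of 7 ((DHQD)2AQN or (DHQ)2AQN, whichever pseudo-enantiomer has the required handedness; MeOH, Et2O, −20 °C) opens the carbonyl next to the future α-keto carbon and gives the hemiester (2R,4S)-5-methoxy-2,4-dimethyl-5-oxopentanoic acid F1. BH3·SMe2 reduces only the free acid to methyl (2S,4R)-5-hydroxy-2,4-dimethylpentanoate F2, which closes under catalytic TsOH in toluene to the lactone (3S,5R)-3,5-dimethyloxan-2-one F3. Aryllithium 8, made from 6 with n-BuLi as in step 4, is added to F3 at −78 °C; the lithium lactolate does not collapse before work-up, so only one aryl group adds and 11 is released.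

**Step 5 (acid reduced beside the ketone).** Over-reduction of the ketone or borane binding to the pyridine could spoil the selectivity. The fallback sets out from keto acid 10 and comes back at 11. LiAlH4 (THF, 0 °C) reduces acid and ketone alike to the diol (2S,4R)-1-{2,4-bis(benzyloxy)-5-[4-(benzyloxy)phenyl]pyridin-3-yl}-2,4-dimethylpentane-1,5-diol F4 (both C1 epimers, which converge). MnO2 (CH2Cl2, rt) then re-oxidises only the benzylic-type pyridyl carbinol and leaves the primary alcohol, giving 11.

**Step 7 (alkylzinc formed beside a ketone, hindered alkenyl bromide).** Zinc insertion could be slow or the alkylzinc could cyclise onto the ketone. The fallback sets out from iodide 12 and bromide 13 and comes back at 15, with the roles of the partners reversed so that no organozinc is generated beside the ketone. Bromide 13 undergoes Br/Li exchange (t-BuLi, 2 equiv, Et2O, −78 °C, retention) to (Z)-but-2-en-2-yllithium F5 (methyl groups still cis). ZnCl2 converts it into (E)-but-2-en-2-ylzinc chloride F6. F6 is then coupled with alkyl iodide 12 as the electrophile under Pd2(dba)3, tricyclopentylphosphine and N-methylimidazole in THF/NMP at 80 °C (alkyl-electrophile Negishi coupling) to give 15.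

Further compounds
F1 | step 4 | (2R,4S)-5-methoxy-2,4-dimethyl-5-oxopentanoic acid | OC(=O)[C@H](C)C[C@H](C)C(=O)OC
F2 | step 4 | methyl (2S,4R)-5-hydroxy-2,4-dimethylpentanoate | OC[C@H](C)C[C@H](C)C(=O)OC
F3 | step 4 | (3S,5R)-3,5-dimethyloxan-2-one | O=C1OC[C@H](C)C[C@@H]1C
F4 | step 5 | (2S,4R)-1-{2,4-bis(benzyloxy)-5-[4-(benzyloxy)phenyl]pyridin-3-yl}-2,4-dimethylpentane-1,5-diol (C1 epimers) | OC[C@H](C)C[C@H](C)C(O)c1c(OCc2ccccc2)ncc(-c2ccc(OCc3ccccc3)cc2)c1OCc1ccccc1
F5 | step 7 | (Z)-but-2-en-2-yllithium | C/C=C(\C)[Li]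
F6 | step 7 | (E)-but-2-en-2-ylzinc chloride | C/C=C(\C)[Zn]Cl
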